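The data were computed for substances that don't exist; the scatter is artificial.

**Time and charge.** Time is the one thing I count in this flask, so I start from the earlier run and then state what is asked.

| setting | east | flask |
|---|---|---|
| substrate | 0.10 M | 0.10 M |
| acid | 6 mM | 3.00 mM |
| remark | run made earlier |  |
| time |  | 25 h |

east run (percent of the substrate charged)

| time / h | substrate / % | target / % |
|---|---|---|
| 0.200 | 99.2 | 1.0 |
| 0.667 | 96.7 | 2.9 |
| 1.33 | 93.2 | 6.3 |
| 2.00 | 90.7 | 10.4 |
| 2.50 | 87.8 | 11.3 |

(readings scatter by 0.5 percentage points)

- acid is the free proton; pH is minus the decimal logarithm of its molar concentration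
- the analysis behind the earlier runs scatters by 0.5 percentage points, standard deviation

1. part of the substrate that has reacted at 25 h
2. pH of the solution at 25 h

**The ladder.** The substrate lifetime I read from the east run's last reading is 19.2 h, longer than that run's window of 2.50 h, which is the first rung; the reading at 0.667 h gives 19.9 h, so I read no drift in the clock while the substrate reacted reaches twice the acid's fraction of the charge, and I take the acid as kept and the pH as staying at the value its charge gives. Assuming the rate goes with acid (pseudo-first-order in substrate), the flask's fraction of 0.0300 against the east run's 0.0600 stretches the lifetime to 38.4 h, longer than the 25 h asked.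

**Counting turnovers.** The turnover count, the flask's time divided by that lifetime, is 0.651, and since the fraction left is the exponential of minus this count, I commit to 47.8% reacted.

**The result.** The forecast gives 47% and pH 2.52, with the proton “neither consumed nor produced”; the flask gives 55.3% and pH 2.52.

    substrate + target → side product (k = 0.00540 L mol⁻¹ min⁻¹)
    weak acid ⇌ conjugate base + acid, settled at all times (K = 3.20 × 10⁻⁸ M)
    substrate → weak acid + target (k = 3.60 × 10⁻⁶ min⁻¹)
    substrate + acid → weak acid + acid + target (k = 0.140 L mol⁻¹ min⁻¹)

**Where it parts.** The flask's remaining 45% of substrate amounts to 0.799 turnovers against my 0.651. The acid step uses substrate 4.0 times as fast as the step of substrate with target at 10.1 h, but 2.3 times as fast at 25.0 h. For the neighbouring flask with acid at 0.0510 of the charge, my count is 1.11, which gives 33.1% of the substrate left, and that flask holds 26%.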